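**Retrosynthetic overview**
1. The target is epicatechin-(4β→8)-[epicatechin 3-O-gallate]-(4β→8)-[epicatechin 3-O-gallate]; the last step is one hydrogenolysis that removes eighteen benzyl ethers and a C8–Br cap.
2. Key disconnection: the interflavan bond C4(middle unit)–C8(lower unit), made by Ag(I) ionisation of a C4 thioether on a top–middle dimer and Friedel–Crafts capture by C8 of per-benzylated epicatechin gallate. The dimer is assembled in the same flask (C4(top)–C8(middle), TMSOTf on a C4 ether), so three monomers give the whole skeleton and both C4 stereocentres in one operation.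
3. Enabling feature: each C4 is benzylic to a phloroglucinol-type A ring (O1, O5, O7 ortho/para), so it ionises from either C4 epimer. The C=O of the middle unit's 3α-O-galloyl ester sits next to C4 and bridges it as a cis-fused dioxolanylium ring, which forces 4β attack. C8 of each A ring (between O7 and O1) is the unhindered nucleophilic carbon.
4. Temporary groups: C4–O(2-ethoxyethyl) (hard) and C4–S(2,6-xylyl) (soft) leaving groups are both expelled in the key step; C8–Br on the top unit stops oligomerisation and leaves in the final hydrogenolysis.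
5. Rings: none of the target's rings is built. The three chroman systems with their six C2/C3 stereocentres come from (−)-epicatechin through one common tetra-O-benzyl ether; only the transient dioxolanylium ring forms and reopens.

Key step: step 8

Remark: the C4 ether and thioether leaving groups are drawn as the expected 4β epimers; any 4α epimer is carried along, because the key step ionises both to the same cation, and 3,4,5-tris(benzyloxy)benzoic acid is taken as a commercial reagent.

**Route**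

Step 1
Reactants: 1 (−)-epicatechin; 2 benzyl bromide
Product: 3 5,7,3',4'-tetra-O-benzyl-(−)-epicatechin
Conditions: BnBr (4.4 equiv), K2CO3, DMF, 0 °C to rt, Ar
Reagents that add atoms: benzyl bromide (2), BrCc1ccccc1
Why: Williamson ether synthesis in which carbonate deprotonates only the four phenols, so the secondary 3-OH stays free and no stereocentre is touched.

Step 2
Reactants: 3 5,7,3',4'-tetra-O-benzyl-(−)-epicatechin; 4 3,4,5-tris(benzyloxy)benzoic acid
Product: 5 5,7,3',4'-tetra-O-benzyl-3-O-(3,4,5-tri-O-benzylgalloyl)-(−)-epicatechin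
Conditions: DCC, DMAP (cat.), CH2Cl2, rt
Reagents that add atoms: 3,4,5-tris(benzyloxy)benzoic acid (4), OC(=O)c1cc(OCc2ccccc2)c(OCc2ccccc2)c(OCc2ccccc2)c1
Why: Steglich esterification of the 3-OH, which retains C3 because the C3–O bond is not broken.

Step 3
Reactants: 3 5,7,3',4'-tetra-O-benzyl-(−)-epicatechin; 6 2-ethoxyethanol
Product: 7 5,7,3',4'-tetra-O-benzyl-4β-(2-ethoxyethoxy)-(−)-epicatechin
Conditions: DDQ (2 equiv), 2-ethoxyethanol (excess), CH2Cl2, rt
Reagents that add atoms: 2-ethoxyethanol (6), CCOCCO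
Why: DDQ benzylic oxidation (hydride abstraction from C4, activated by the O1/O5/O7-substituted A ring) with capture of the cation by the alcohol anti to the axial 3α-OH, which should give the 4β ether.

Step 4
Reactants: 7 5,7,3',4'-tetra-O-benzyl-4β-(2-ethoxyethoxy)-(−)-epicatechin; 8 2,6-dimethylbenzenethiol
Product: 9 5,7,3',4'-tetra-O-benzyl-4β-(2,6-dimethylphenylthio)-(−)-epicatechin
Conditions: thiol (4 equiv), BF3·OEt2 (cat.), CH2Cl2, −78 to −40 °C
Reagents that add atoms: 2,6-dimethylbenzenethiol (8), Cc1cccc(C)c1S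
Why: Lewis acid catalysed SN1 thiol exchange (thiolysis) at C4, in which the excess soft thiol outcompetes the arene carbons and adds mainly anti to the 3α-OH.

Step 5
Reactants: 9 5,7,3',4'-tetra-O-benzyl-4β-(2,6-dimethylphenylthio)-(−)-epicatechin; 4 3,4,5-tris(benzyloxy)benzoic acid
Product: 10 5,7,3',4'-tetra-O-benzyl-3-O-(3,4,5-tri-O-benzylgalloyl)-4β-(2,6-dimethylphenylthio)-(−)-epicatechin
Conditions: DCC, DMAP, CH2Cl2, rt
Reagents that add atoms: 3,4,5-tris(benzyloxy)benzoic acid (4), OC(=O)c1cc(OCc2ccccc2)c(OCc2ccccc2)c(OCc2ccccc2)c1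
Why: Steglich esterification of the 3-OH, to which the hindered aryl thioether is inert and which leaves C3 and C4 untouched.

Step 6
Reactants: 3 5,7,3',4'-tetra-O-benzyl-(−)-epicatechin; 11 N-bromosuccinimide
Product: 12 8-bromo-5,7,3',4'-tetra-O-benzyl-(−)-epicatechin
Conditions: NBS (1.0 equiv), CH2Cl2, −78 °C to rt
Reagents that add atoms: N-bromosuccinimide (11), O=C1CCC(=O)N1Br
Why: Electrophilic aromatic bromination at C8, the least hindered activated A-ring carbon (between O7 and ring O1, whereas C6 lies between two benzyloxy groups).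

Step 7
Reactants: 12 8-bromo-5,7,3',4'-tetra-O-benzyl-(−)-epicatechin; 6 2-ethoxyethanol
Product: 13 8-bromo-5,7,3',4'-tetra-O-benzyl-4β-(2-ethoxyethoxy)-(−)-epicatechin
Conditions: DDQ (2 equiv), 2-ethoxyethanol (excess), CH2Cl2, rt
Reagents that add atoms: 2-ethoxyethanol (6), CCOCCO
Why: DDQ benzylic oxidation at C4 with alcohol capture anti to the 3α-OH, as in step 3; the aryl bromide is inert.

Step 8
Reactants: 13 8-bromo-5,7,3',4'-tetra-O-benzyl-4β-(2-ethoxyethoxy)-(−)-epicatechin; 10 5,7,3',4'-tetra-O-benzyl-3-O-(3,4,5-tri-O-benzylgalloyl)-4β-(2,6-dimethylphenylthio)-(−)-epicatechin; 5 5,7,3',4'-tetra-O-benzyl-3-O-(3,4,5-tri-O-benzylgalloyl)-(−)-epicatechin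
Product: 16 bromine-capped octadeca-O-benzyl trimer (protected target), via dimer thioether 14 (not isolated), via dioxolanylium triflate 15 (not isolated)
Conditions: (i) 13 and 10 (1:1), TMSOTf (0.1 equiv), 4 Å MS, CH2Cl2, −78 °C; (ii) 5 (2 equiv), AgOTf (1.5 equiv), −78 to −30 °C; then Et3N
Reagents that add atoms: none
Why: In stage (i) catalytic TMSOTf should ionise only the hard C4–O ether of 13 to its trioxygenated benzylic cation, which the free C8 of 10 captures on the β face, anti to the axial 3α-OH; the soft, hindered C4–S bond of 10 and the bromine-blocked C8 of 13 stay silent, so a single dimer 14 should form without oligomers. In stage (ii) Ag(I) pulls the thiolate off C4 of 14 from either C4 epimer and the α-oriented 3-O-galloyl carbonyl closes onto the cation (5-exo-trig) to give the cis-fused 1,3-dioxolan-2-ylium ion 15, whose α face is thereby blocked. C8 of 5 opens 15 at C4 from the β face, which sets the 4β (3,4-trans) configuration stereoconvergently and returns the gallate ester intact. The closest known reaction types are the Lewis acid mediated Friedel–Crafts C4–C8 coupling of 4-alkoxyflavan-3-ols, the thiophile-promoted coupling of 4-thioflavans, and 1,2-trans glycosylation by acyl neighbouring-group participation under orthogonal hard-then-soft one-pot activation. No ring of the product is closed, and the two new stereocentres (C4 of the top and of the middle unit) are each controlled by the adjacent 3α-oxygen substituent, the free OH in stage (i) and the participating ester in stage (ii). The step needs C8 over C6 regioselectivity, secured by the benzyloxy-flanked, more hindered C6 positions, and chemoselectivity between the two electrophiles, secured by the O/S leaving-group pair and the order of the promoters.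

Step 9
Reactants: 16 bromine-capped octadeca-O-benzyl trimer
Product: 17 epicatechin-(4β→8)-epicatechin 3-O-gallate-(4β→8)-epicatechin 3-O-gallate (target)
Conditions: H2 (1 atm), Pd(OH)2/C, Et3N (1.0 equiv), THF/MeOH/H2O, rt; Sephadex LH-20
Reagents that add atoms: none
Why: Catalytic hydrogenolysis should cleave the eighteen benzyl ethers and the aryl C–Br bond in one operation, while the two esters, the interflavan bonds and all eight stereocentres are not affected.

**Compound list**

1 | (−)-epicatechin, (2R,3R) | O[C@@H]1Cc2c(O)cc(O)cc2O[C@@H]1c1ccc(O)c(O)c1 | starting material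
2 | benzyl bromide | BrCc1ccccc1 | starting material
3 | 5,7,3',4'-tetra-O-benzyl-(−)-epicatechin | O[C@@H]1Cc2c(OCc3ccccc3)cc(OCc3ccccc3)cc2O[C@@H]1c1ccc(OCc2ccccc2)c(OCc2ccccc2)c1 | intermediate
4 | 3,4,5-tris(benzyloxy)benzoic acid | OC(=O)c1cc(OCc2ccccc2)c(OCc2ccccc2)c(OCc2ccccc2)c1 | starting material
5 | 5,7,3',4'-tetra-O-benzyl-3-O-(3,4,5-tri-O-benzylgalloyl)-(−)-epicatechin (lower unit, C8 nucleophile) | O=C(O[C@@H]1Cc2c(OCc3ccccc3)cc(OCc3ccccc3)cc2O[C@@H]1c1ccc(OCc2ccccc2)c(OCc2ccccc2)c1)c1cc(OCc2ccccc2)c(OCc2ccccc2)c(OCc2ccccc2)c1 | intermediate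
6 | 2-ethoxyethanol | CCOCCO | starting material
7 | 5,7,3',4'-tetra-O-benzyl-4β-(2-ethoxyethoxy)-(−)-epicatechin (4-OR trans to 3α-OH) | O[C@@H]1[C@@H](OCCOCC)c2c(OCc3ccccc3)cc(OCc3ccccc3)cc2O[C@@H]1c1ccc(OCc2ccccc2)c(OCc2ccccc2)c1 | intermediate
8 | 2,6-dimethylbenzenethiol | Cc1cccc(C)c1S | starting material
9 | 5,7,3',4'-tetra-O-benzyl-4β-(2,6-dimethylphenylthio)-(−)-epicatechin | O[C@@H]1[C@@H](Sc2c(C)cccc2C)c2c(OCc3ccccc3)cc(OCc3ccccc3)cc2O[C@@H]1c1ccc(OCc2ccccc2)c(OCc2ccccc2)c1 | intermediate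
10 | 5,7,3',4'-tetra-O-benzyl-3-O-(3,4,5-tri-O-benzylgalloyl)-4β-(2,6-dimethylphenylthio)-(−)-epicatechin (middle unit) | O=C(O[C@@H]1[C@@H](Sc2c(C)cccc2C)c2c(OCc3ccccc3)cc(OCc3ccccc3)cc2O[C@@H]1c1ccc(OCc2ccccc2)c(OCc2ccccc2)c1)c1cc(OCc2ccccc2)c(OCc2ccccc2)c(OCc2ccccc2)c1 | intermediate
11 | N-bromosuccinimide | O=C1CCC(=O)N1Br | starting material
12 | 8-bromo-5,7,3',4'-tetra-O-benzyl-(−)-epicatechin | O[C@@H]1Cc2c(OCc3ccccc3)cc(OCc3ccccc3)c(Br)c2O[C@@H]1c1ccc(OCc2ccccc2)c(OCc2ccccc2)c1 | intermediate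
13 | 8-bromo-5,7,3',4'-tetra-O-benzyl-4β-(2-ethoxyethoxy)-(−)-epicatechin (top unit) | O[C@@H]1[C@@H](OCCOCC)c2c(OCc3ccccc3)cc(OCc3ccccc3)c(Br)c2O[C@@H]1c1ccc(OCc2ccccc2)c(OCc2ccccc2)c1 | intermediate
14 | dimer thioether: [8-bromo-tetra-O-benzyl-epicatechin]-(4β→8)-[tetra-O-benzyl-3-O-(tri-O-benzylgalloyl)-4β-(2,6-dimethylphenylthio)-epicatechin] | O=C(O[C@@H]1[C@@H](Sc2c(C)cccc2C)c2c(OCc5ccccc5)cc(OCc5ccccc5)c([C@H]3c4c(OCc5ccccc5)cc(OCc5ccccc5)c(Br)c4O[C@H](c4ccc(OCc5ccccc5)c(OCc5ccccc5)c4)[C@@H]3O)c2O[C@@H]1c1ccc(OCc5ccccc5)c(OCc5ccccc5)c1)c1cc(OCc5ccccc5)c(OCc5ccccc5)c(OCc5ccccc5)c1 | intermediate (not isolated)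
15 | dioxolanylium triflate: 2-(3,4,5-tribenzyloxyphenyl)-1,3-dioxolan-2-ylium ring cis-fused across O3–C3–C4–O of the middle unit on the α face, top unit unchanged | [O-]S(=O)(=O)C(F)(F)F.c1(C6=[O+][C@@H]7[C@H](O6)c2c(OCc5ccccc5)cc(OCc5ccccc5)c([C@H]3c4c(OCc5ccccc5)cc(OCc5ccccc5)c(Br)c4O[C@H](c4ccc(OCc5ccccc5)c(OCc5ccccc5)c4)[C@@H]3O)c2O[C@@H]7c2ccc(OCc5ccccc5)c(OCc5ccccc5)c2)cc(OCc5ccccc5)c(OCc5ccccc5)c(OCc5ccccc5)c1 | intermediate (not isolated)
16 | bromine-capped octadeca-O-benzyl trimer: [8-bromo-tetra-O-benzyl-epicatechin]-(4β→8)-[tetra-O-benzyl-3-O-(tri-O-benzylgalloyl)-epicatechin]-(4β→8)-[tetra-O-benzyl-3-O-(tri-O-benzylgalloyl)-epicatechin] | O=C(O[C@@H]1[C@@H](c2c(OCc5ccccc5)cc(OCc5ccccc5)c3c2O[C@H](c2ccc(OCc5ccccc5)c(OCc5ccccc5)c2)[C@H](OC(=O)c2cc(OCc5ccccc5)c(OCc5ccccc5)c(OCc5ccccc5)c2)C3)c2c(OCc5ccccc5)cc(OCc5ccccc5)c([C@H]3c4c(OCc5ccccc5)cc(OCc5ccccc5)c(Br)c4O[C@H](c4ccc(OCc5ccccc5)c(OCc5ccccc5)c4)[C@@H]3O)c2O[C@@H]1c1ccc(OCc5ccccc5)c(OCc5ccccc5)c1)c1cc(OCc5ccccc5)c(OCc5ccccc5)c(OCc5ccccc5)c1 | intermediate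
17 | epicatechin-(4β→8)-epicatechin 3-O-gallate-(4β→8)-epicatechin 3-O-gallate (all units 2R,3R; both interflavan bonds 4β, trans to the 3-oxygen) | O=C(O[C@@H]1[C@@H](c2c(O)cc(O)c3c2O[C@H](c2ccc(O)c(O)c2)[C@H](OC(=O)c2cc(O)c(O)c(O)c2)C3)c2c(O)cc(O)c([C@H]3c4c(O)cc(O)cc4O[C@H](c4ccc(O)c(O)c4)[C@@H]3O)c2O[C@@H]1c1ccc(O)c(O)c1)c1cc(O)c(O)c(O)c1 | target

**Summary**

Total step count: 9. Longest linear sequence: 6 steps (steps 1, 3, 4, 5, 8, 9).

Steps most likely to fail:

Step 8. What may go wrong is cross-talk between the two activations in one flask: premature ionisation of the C4–S bond by the hard promoter, transfer of the arylthio group to the first cation, or carry-over of unreacted monomers into stage (ii), any of which would give mixtures of dimers. The fallback inverts the order of the two bond formations and isolates the intermediate. Setting out from 10 and 5, AgOTf in CH2Cl2 at −40 °C with 5 in threefold excess should give, by the same neighbouring-group-controlled Friedel–Crafts alkylation, the lower dimer per-O-benzylated epicatechin 3-O-gallate-(4β→8)-epicatechin 3-O-gallate F1. After chromatography F1, whose only unhindered nucleophilic carbon is C8 of its upper unit, would be alkylated by the bromine-capped ether 13 under catalytic TMSOTf at −78 °C, which comes back to the route at 16.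

Step 9. What may go wrong is stalling of the hydrogenolysis through catalyst poisoning by traces of sulfur or silver or through inhibition by the amine, and acid-promoted cleavage of the interflavan bonds if hydrogen bromide is released unbuffered. The fallback separates the two tasks. Setting out from 16, radical hydrodebromination (Bu3SnH, AIBN, toluene, 80 °C) should give the bromine-free octadeca-O-benzyl trimer F3, which after chromatography is hydrogenolysed under neutral conditions (H2, Pd(OH)2/C, THF/MeOH/H2O, rt), coming back to the route at 17.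

Step 4. What may go wrong is Friedel–Crafts self-condensation of the C4 cation with the free C8 of a second molecule competing with capture by the hindered thiol. The fallback changes the order so that the cation is tempered by the ester. Setting out from 7, Steglich esterification with 4 (DCC, DMAP, CH2Cl2) should give 5,7,3',4'-tetra-O-benzyl-3-O-(3,4,5-tri-O-benzylgalloyl)-4β-(2-ethoxyethoxy)-epicatechin F2. Thiol exchange on F2 with 8 (BF3·OEt2, CH2Cl2, −40 °C) would then proceed through the less electrophilic dioxolanylium resting state, which prefers the soft thiol to arene carbons, and comes back to the route at 10.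

**Further compounds**

F1 | step 8 | per-O-benzylated epicatechin 3-O-gallate-(4β→8)-epicatechin 3-O-gallate (lower dimer, free C8 on the upper unit) | O=C(O[C@@H]1[C@@H](c2c(OCc5ccccc5)cc(OCc5ccccc5)c3c2O[C@H](c2ccc(OCc5ccccc5)c(OCc5ccccc5)c2)[C@H](OC(=O)c2cc(OCc5ccccc5)c(OCc5ccccc5)c(OCc5ccccc5)c2)C3)c2c(OCc5ccccc5)cc(OCc5ccccc5)cc2O[C@@H]1c1ccc(OCc5ccccc5)c(OCc5ccccc5)c1)c1cc(OCc5ccccc5)c(OCc5ccccc5)c(OCc5ccccc5)c1
F2 | step 4 | 5,7,3',4'-tetra-O-benzyl-3-O-(3,4,5-tri-O-benzylgalloyl)-4β-(2-ethoxyethoxy)-(−)-epicatechin | O=C(O[C@@H]1[C@@H](OCCOCC)c2c(OCc3ccccc3)cc(OCc3ccccc3)cc2O[C@@H]1c1ccc(OCc2ccccc2)c(OCc2ccccc2)c1)c1cc(OCc2ccccc2)c(OCc2ccccc2)c(OCc2ccccc2)c1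
F3 | step 9 | bromine-free octadeca-O-benzyl trimer (16 with H in place of Br at C8 of the top unit) | O=C(O[C@@H]1[C@@H](c2c(OCc5ccccc5)cc(OCc5ccccc5)c3c2O[C@H](c2ccc(OCc5ccccc5)c(OCc5ccccc5)c2)[C@H](OC(=O)c2cc(OCc5ccccc5)c(OCc5ccccc5)c(OCc5ccccc5)c2)C3)c2c(OCc5ccccc5)cc(OCc5ccccc5)c([C@H]3c4c(OCc5ccccc5)cc(OCc5ccccc5)cc4O[C@H](c4ccc(OCc5ccccc5)c(OCc5ccccc5)c4)[C@@H]3O)c2O[C@@H]1c1ccc(OCc5ccccc5)c(OCc5ccccc5)c1)c1cc(OCc5ccccc5)c(OCc5ccccc5)c(OCc5ccccc5)c1
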